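After 60.0 min, on average 36.1 % of the charged E is left in the 3 earlier runs. Their charges of E run from 39 mM to 86 mM, yet these readings lie within 1.8 percentage points. So c_E is taken to lose the same share in each hour.

| flask | E | X | remark | time |
|---|---|---|---|---|
| amber | 55 mM | 0.19 mM | run made earlier |  |
| grey | 86 mM | 0.19 mM | run made earlier |  |
| violet | 39 mM | 0.38 mM | run made earlier |  |
| alder | 39 mM | 0.19 mM |  | 1.0 h |
| birch | 39 mM | 0.19 mM |  | 2.0 h |

| run | time / min | G / % | E / % |
|---|---|---|---|
| amber | 5.00 | 0 | 92.5 |
| amber | 15.0 | 1.5 | 79.7 |
| amber | 30.0 | 3.2 | 61.8 |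
| amber | 40.0 | 4.8 | 52.4 |
| amber | 60.0 | 7.1 | 36.8 |
| grey | 12.0 | 1.1 | 82.9 |
| grey | 25.0 | 3.7 | 65.8 |
| grey | 40.0 | 5.9 | 49.8 |
| grey | 50.0 | 7.3 | 41.7 |
| grey | 60.0 | 9.4 | 35.0 |
| violet | 5.00 | 0.1 | 93.0 |
| violet | 10.0 | 0.4 | 85.0 |
| violet | 15.0 | 1.2 | 79.1 |
| violet | 30.0 | 4.0 | 60.5 |
| violet | 60.0 | 7.2 | 36.6 |

(each reading ± 0.5 percentage points)

- the average divides the monomer in chains by the number of chains begun, living and dead together
- the analysis behind the earlier runs scatters by 0.5 percentage points, standard deviation
- on the list of suspects stand: E + X -> J + G; E + J -> G + J; E -> Q; 2 X -> Z; J + G -> D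
- the earlier runs do not show the number of chains; that part of a forecast is a guess

1. which of the two ends with the longer chains by the average number of monomer units in a chain (chains begun, living or dead) ("neither" if they lie within 10 %) (alder / birch / neither)
2. average number of monomer units in a chain (chains begun, living or dead) at the end, alder
3. average number of monomer units in a chain (chains begun, living or dead) at the end, birch

Alder and birch differ in time of reading. The asked length is the number-average degree of polymerisation: G divided by chains begun. A bench rule says that with a fixed count of chains, G and so the length grow in step with the spent share, the part of the charged E that has gone. After 1.0 h the spent share is 63.9 %. After 2.0 h it is 86.9 %. The rule therefore puts birch at 1.36 times alder, and the count of chains cancels.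

The rule needs G per E spent to stand still, and the grey readings do not show that. That ratio reads 6.43 % at 12.0 min and 14.5 % at 60.0 min, a rise by a factor of 2.26. Chains are thus probably still starting, so the rule is used here for the ratio of lengths, and their size remains unknown. The reckoning here says birch, outside the 10 % margin.

The forecast also says birch, with 22 for alder (range 12 to 50) and 30 for birch (range 16 to 70). It notes: “Chains begun are not observed.”

Alder ends at 89.1 and birch at 128, so birch is longer.

    E + X → J + G (k = 0.114 M⁻¹ min⁻¹)
    E + J → G + J, rate k2*[J]*[E] (k = 99.7 M⁻¹ min⁻¹)
    E → Q (k = 0.0148 min⁻¹)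
    2 X → Z (k = 67.2 M⁻¹ min⁻¹)
    J + G → D (k = 0.0485 M⁻¹ min⁻¹)

The longer time is the main reason for the gap: birch gives 128, and without the difference in time it gives 89.1. Birch is the alder flask run on, and its E falls from 38.0 % to 13.7 % between the two readings. The lengths stand at 1.44 to one, against the reckoned 1.36. In alder, G divided by the length gives 0.0202 mM of chains begun against the 0.1 mM guessed, and the length of alder is 4.05 times the forecast's. The amber and grey runs show 48.9 % of E spent at 40 min. Scaling alder by that over 63.9 % gives 68.2 for the alder flask read then, and that flask gives 66.5.

The runs were generated by integration for substances that don't exist, noise included.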